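**Assumption:** (R)-5-methylcyclohex-2-en-1-one and (S)-2-methylbutanal are taken as purchasable catalogue compounds. Core positions are numbered C-1 to C-8a (isochromene) and C-1′ to C-6′ (cyclohexenone substituent). None of this route has been run; in step 8 whichever iodane enantiomer delivers the drawn C-7 configuration is taken.

## Retrosynthetic overview

1. The C-7–O ester bond and the C-7 stereocentre are made last, by acyloxylative dearomatisation of a 2-benzopyrylium anhydrobase with the free β-hydroxy acid (chiral λ3-iodane, new).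
2. The pyran ring (C-1 from orthoformate, O-2 from the ketone) is closed on a resorcinol benzyl 1,3-diketone; C-3–C-1′ comes from C-acylation of the kinetic enolate of (R)-5-methylcyclohex-2-enone.
3. The C-4–C-4a bond is made by a 1,2-aryl shift: Kowalski homologation of a benzoate through its ynolate to an arylacetic active ester.
4. The benzene ring is built de novo from 3-methylpentane-2,4-dione and dimethyl oxalate (Claisen, then aldol aromatisation).
5. The acid comes from a D-proline cross-aldol and Pinnick oxidation. Ring order: carbocycle (as arene) first, cyclohexenone bought, pyran next, dearomatisation last.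

## Route

**Step 1**
Reactants: 1 3-methylpentane-2,4-dione; 2 dimethyl oxalate
Product: 4 methyl 3,5-dihydroxy-4-methylbenzoate, via triketo ester 3 (not isolated)
Conditions: LiN(iPr)2 (2.2 equiv), THF, −78 → 0 °C; 2, −78 → 20 °C; then 1,8-diazabicyclo[5.4.0]undec-7-ene (cat.), MeOH, 40 °C; aq. HCl
Reagents that add atoms: none
Why: Crossed Claisen condensation at the terminal carbon of doubly deprotonated 1 gives 3, whose methyl ketone closes onto the activated 2-keto group (intramolecular aldol condensation), and loss of water with enolisation gives the resorcinol ring (biomimetic polyketone aromatisation); no stereocentre is formed.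

**Step 2**
Reactants: 4 methyl 3,5-dihydroxy-4-methylbenzoate
Product: 5 methyl 3,5-bis[(tert-butyldimethylsilyl)oxy]-4-methylbenzoate
Conditions: tBuMe2SiCl (2.4 equiv), imidazole, DMF, 20 °C
Reagents that add atoms: tert-butyldimethylsilyl chloride (CC(C)(C)[Si](C)(C)Cl)
Why: Standard phenol silylation masks the two acidic OH groups for the organolithium chemistry of step 3.

**Step 3**
Reactants: 5 methyl 3,5-bis[(tert-butyldimethylsilyl)oxy]-4-methylbenzoate
Product: 8 pentafluorophenyl 2-{3,5-bis[(tert-butyldimethylsilyl)oxy]-4-methylphenyl}acetate, via lithium dibromoenolate 6 (not isolated), via lithium ynolate 7 (not isolated)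
Conditions: CH2Br2, lithium 2,2,6,6-tetramethylpiperidide, THF, −78 °C; LiN(SiMe3)2; sec-BuLi, −78 → 20 °C; C6F5OH (3 equiv), −78 → 0 °C; aq. NH4Cl
Reagents that add atoms: dibromomethane (BrCBr); pentafluorophenol (Oc1c(F)c(F)c(F)c(F)c1F)
Why: Kowalski ester homologation: LiCHBr2 adds to the ester to give 6, Br/Li exchange triggers the 1,2-aryl shift (Fritsch–Buttenberg–Wiechell type) to ynolate 7, and C-protonation with trapping by pentafluorophenol gives the one-carbon-extended active ester; no stereocentre is involved.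

**Step 4**
Reactants: 8 pentafluorophenyl 2-{3,5-bis[(tert-butyldimethylsilyl)oxy]-4-methylphenyl}acetate; 9 (R)-5-methylcyclohex-2-en-1-one
Product: 11 (5R)-6-[2-(3,5-dihydroxy-4-methylphenyl)acetyl]-5-methylcyclohex-2-en-1-one, via bis-silyl diketone 10 (not isolated)
Conditions: 9 (2.2 equiv), LiN(iPr)2 (2.2 equiv), THF, −78 °C; 8, −78 → −20 °C; then AcOH, Bu4NF, 0 → 20 °C
Reagents that add atoms: none
Why: Claisen-type C-acylation of the kinetic (C-6, cross-conjugated) lithium enolate of 9 by the active ester gives the 1,3-diketone, the second equivalent of enolate absorbs the acidic product proton, and fluoride then cleaves the aryl silyl ethers; C-5 of 9 is untouched and C-6 is an enolised, freely equilibrating position.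

**Step 5**
Reactants: 11 (5R)-6-[2-(3,5-dihydroxy-4-methylphenyl)acetyl]-5-methylcyclohex-2-en-1-one
Product: 12 8-hydroxy-7-methyl-3-[(1R,6R)-6-methyl-2-oxocyclohex-3-en-1-yl]-6H-isochromen-6-one
Conditions: HC(OMe)3, CF3CO2H, CH2Cl2, 0 → 20 °C; aq. NaOAc
Reagents that add atoms: trimethyl orthoformate (COC(OC)OC)
Why: Acid-mediated ring formylation ortho to OH (the two open positions are equivalent), attack of the benzyl-ketone enol oxygen on the formyl carbon and loss of methanol give the 2-benzopyrylium ion (classical benzopyrylium synthesis), isolated after buffering as its neutral anhydrobase; the epimerisable C-1′ settles trans (diequatorial) to the C-6′ methyl.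

**Step 6**
Reactants: 13 propanal; 14 (S)-2-methylbutanal
Product: 15 (2R,3R,4S)-3-hydroxy-2,4-dimethylhexanal
Conditions: D-proline (10 mol%), DMF, 4 °C, 13 added over 24 h to 14 (1.5 equiv)
Reagents that add atoms: none
Why: Proline-catalysed direct cross-aldol (enamine catalysis): the propanal enamine adds to the α-branched, poorly enolisable acceptor, D-proline setting (2R,3R) (anti); this is also the Felkin (3,4-syn) sense for the (S)-aldehyde, so catalyst and substrate control are matched.

**Step 7**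
Reactants: 15 (2R,3R,4S)-3-hydroxy-2,4-dimethylhexanal
Product: 16 (2R,3R,4S)-3-hydroxy-2,4-dimethylhexanoic acid
Conditions: NaClO2, NaH2PO4, 2-methylbut-2-ene, tBuOH/H2O, 0 → 20 °C
Reagents that add atoms: sodium chlorite ([Na+].[O-]Cl=O)
Why: Pinnick oxidation converts the aldehyde to the acid under buffered conditions that neither epimerise C-2 nor touch the free secondary alcohol.

**Step 8**
Reactants: 12 8-hydroxy-7-methyl-3-[(1R,6R)-6-methyl-2-oxocyclohex-3-en-1-yl]-6H-isochromen-6-one; 16 (2R,3R,4S)-3-hydroxy-2,4-dimethylhexanoic acid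
Product: 18 muyocopronone A, via diacyloxyiodane 17 (not isolated)
Conditions: 16 (2.1 equiv), dimethyl 2,2'-{[2-(diacetoxy-λ3-iodanyl)-1,3-phenylene]bis(oxy)}dipropanoate (1.05 equiv) as the enantiomer that leads to the (7S) ester, PhCl, 40 °C, 20 mbar (removal of AcOH); then 12, CH2Cl2, −40 → 0 °C
Reagents that add atoms: none
Why: Proposed new method: ligand exchange of the lactate-derived C2-symmetric diacetoxy-λ3-iodane with 16 gives 17; the acidic enol OH of 12 (a vinylogous 2-methyl-1,3-diketone enol) displaces one carboxylate on trivalent iodine and the other carboxylate is delivered to C-7 with reductive loss of the aryl iodide, the lactate arms shielding one enol face so that C-7–O forms as (7S) (any 7R product is a separable diastereomer because 16 is enantiopure), while C-1′ stays trans by equilibration; the closest known reactions are α-acyloxylation of 1,3-dicarbonyl enols by (diacyloxyiodo)arenes, Pb(OAc)4 7-acetoxylation of 2-benzopyrylium salts and chiral aryl-λ3-iodane dearomatising spirolactonisation of phenols.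

## Compound list

1 | 3-methylpentane-2,4-dione | CC(=O)C(C)C(C)=O | starting material
2 | dimethyl oxalate | COC(=O)C(=O)OC | starting material
3 | methyl 5-methyl-2,4,6-trioxoheptanoate | COC(=O)C(=O)CC(=O)C(C)C(C)=O | intermediate
4 | methyl 3,5-dihydroxy-4-methylbenzoate | COC(=O)c1cc(O)c(C)c(O)c1 | intermediate
5 | methyl 3,5-bis[(tert-butyldimethylsilyl)oxy]-4-methylbenzoate | COC(=O)c1cc(O[Si](C)(C)C(C)(C)C)c(C)c(O[Si](C)(C)C(C)(C)C)c1 | intermediate
6 | lithium 1-{3,5-bis[(tert-butyldimethylsilyl)oxy]-4-methylphenyl}-2,2-dibromoethen-1-olate | [Li]OC(=C(Br)Br)c1cc(O[Si](C)(C)C(C)(C)C)c(C)c(O[Si](C)(C)C(C)(C)C)c1 | intermediate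
7 | lithium 2-{3,5-bis[(tert-butyldimethylsilyl)oxy]-4-methylphenyl}ethyn-1-olate | [Li]OC#Cc1cc(O[Si](C)(C)C(C)(C)C)c(C)c(O[Si](C)(C)C(C)(C)C)c1 | intermediate
8 | pentafluorophenyl 2-{3,5-bis[(tert-butyldimethylsilyl)oxy]-4-methylphenyl}acetate | O=C(Cc1cc(O[Si](C)(C)C(C)(C)C)c(C)c(O[Si](C)(C)C(C)(C)C)c1)Oc1c(F)c(F)c(F)c(F)c1F | intermediate
9 | (R)-5-methylcyclohex-2-en-1-one | C[C@@H]1CC=CC(=O)C1 | starting material
10 | (5R)-6-(2-{3,5-bis[(tert-butyldimethylsilyl)oxy]-4-methylphenyl}acetyl)-5-methylcyclohex-2-en-1-one (C-6 not fixed) | C[C@@H]1CC=CC(=O)C1C(=O)Cc1cc(O[Si](C)(C)C(C)(C)C)c(C)c(O[Si](C)(C)C(C)(C)C)c1 | intermediate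
11 | (5R)-6-[2-(3,5-dihydroxy-4-methylphenyl)acetyl]-5-methylcyclohex-2-en-1-one (enolised 1,3-diketone, C-6 not fixed) | C[C@@H]1CC=CC(=O)C1C(=O)Cc1cc(O)c(C)c(O)c1 | intermediate
12 | 8-hydroxy-7-methyl-3-[(1R,6R)-6-methyl-2-oxocyclohex-3-en-1-yl]-6H-isochromen-6-one | CC1=C(O)C2=COC(=CC2=CC1=O)[C@@H]3C(=O)C=CC[C@H]3C | intermediate
13 | propanal | CCC=O | starting material
14 | (S)-2-methylbutanal | CC[C@H](C)C=O | starting material
15 | (2R,3R,4S)-3-hydroxy-2,4-dimethylhexanal | CC[C@H](C)[C@@H](O)[C@@H](C)C=O | intermediate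
16 | (2R,3R,4S)-3-hydroxy-2,4-dimethylhexanoic acid | CC[C@H](C)[C@@H](O)[C@@H](C)C(=O)O | intermediate
17 | dimethyl 2,2'-{[2-(bis{[(2R,3R,4S)-3-hydroxy-2,4-dimethylhexanoyl]oxy}-λ3-iodanyl)-1,3-phenylene]bis(oxy)}dipropanoate (from one enantiomer of the C2-symmetric iodane; the lactate arms are named and drawn without stereodescriptors) | COC(=O)C(C)Oc1cccc(OC(C)C(=O)OC)c1I(OC(=O)[C@H](C)[C@H](O)[C@@H](C)CC)OC(=O)[C@H](C)[C@H](O)[C@@H](C)CC | intermediate
18 | muyocopronone A, (7S)-7-methyl-3-[(1R,6R)-6-methyl-2-oxocyclohex-3-en-1-yl]-6,8-dioxo-7,8-dihydro-6H-isochromen-7-yl (2R,3R,4S)-3-hydroxy-2,4-dimethylhexanoate | CC[C@H](C)[C@@H](O)[C@@H](C)C(=O)O[C@@]1(C)C(=O)C=C2C=C([C@@H]3C(=O)C=CC[C@H]3C)OC=C2C1=O | target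

## Step count and risks

Total steps: 8. Longest linear sequence: 6 (steps 1, 2, 3, 4, 5, 8); steps 6 and 7 make the acid in parallel.

**Step 1 (ring closure of 3).** O-cyclisation of 3 to a γ-pyrone, Dieckmann closure to a cyclopentanetrione or retro-Claisen cleavage could outrun the aldol aromatisation. Fallback: set out again from 1 and 2 and make 3 as before, but close it deliberately on oxygen with HCl in MeOH to the crystalline pyranone methyl 5,6-dimethyl-4-oxo-4H-pyran-2-carboxylate F1. Then open the pyranone and re-close it on carbon with aqueous Ba(OH)2 at 80 °C (pyrone-to-resorcinol ring transformation, the ester being hydrolysed on the way) to 3,5-dihydroxy-4-methylbenzoic acid F2. Re-esterify F2 (MeOH, H2SO4) to come back to the route at 4.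

**Step 4 (C-acylation).** The arylacetyl ester is more acidic than the enone, so proton transfer followed by Michael addition or O-acylation may compete. Fallback: set out from 8 and reduce it with iBu2AlH (CH2Cl2, −78 °C) to 2-{3,5-bis[(tert-butyldimethylsilyl)oxy]-4-methylphenyl}acetaldehyde F3. Add F3 to the kinetic lithium enolate of 9 at −78 °C (aldol addition is faster than proton transfer) to give the β-hydroxy ketone (5R)-6-(2-{3,5-bis[(tert-butyldimethylsilyl)oxy]-4-methylphenyl}-1-hydroxyethyl)-5-methylcyclohex-2-en-1-one F4. Oxidise F4 with Dess–Martin periodinane to 10 and desilylate with Bu4NF/AcOH as in step 4 to come back at 11.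

**Step 8 (proposed new step).** The iodane may attack the C-1′ enol or C-5 instead of C-7, the facial selectivity may be low, and residual acetate may be transferred. Fallback with known chemistry: set out from 12 and hydroxylate C-7 with 2-iodoxybenzoic acid and Bu4NI in CF3CO2H/ClCH2CH2Cl (the established oxidation of 2-benzopyrylium salts) to the tertiary alcohol 7-hydroxy-7-methyl-3-[(1R,6R)-6-methyl-2-oxocyclohex-3-en-1-yl]-6H-isochromene-6,8(7H)-dione F5, obtained as both C-7 epimers. In parallel silylate 15 (tBuMe2SiOSO2CF3, 2,6-lutidine) to (2R,3R,4S)-3-[(tert-butyldimethylsilyl)oxy]-2,4-dimethylhexanal F6 and oxidise it with NaClO2 to (2R,3R,4S)-3-[(tert-butyldimethylsilyl)oxy]-2,4-dimethylhexanoic acid F7. Couple F5 with F7 (dicyclohexylcarbodiimide, 4-dimethylaminopyridine, CH2Cl2) and separate the (7S) ester O-silyl muyocopronone A F8 from its diastereomer 7-epi-O-silyl muyocopronone A F9 by chromatography. Remove the silyl group from F8 with HF·pyridine to come back at 18.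

## Further compounds

F1 | step 1 | methyl 5,6-dimethyl-4-oxo-4H-pyran-2-carboxylate | COC(=O)C1=CC(=O)C(C)=C(C)O1
F2 | step 1 | 3,5-dihydroxy-4-methylbenzoic acid | OC(=O)c1cc(O)c(C)c(O)c1
F3 | step 4 | 2-{3,5-bis[(tert-butyldimethylsilyl)oxy]-4-methylphenyl}acetaldehyde | O=CCc1cc(O[Si](C)(C)C(C)(C)C)c(C)c(O[Si](C)(C)C(C)(C)C)c1
F4 | step 4 | (5R)-6-(2-{3,5-bis[(tert-butyldimethylsilyl)oxy]-4-methylphenyl}-1-hydroxyethyl)-5-methylcyclohex-2-en-1-one | C[C@@H]1CC=CC(=O)C1C(O)Cc1cc(O[Si](C)(C)C(C)(C)C)c(C)c(O[Si](C)(C)C(C)(C)C)c1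
F5 | step 8 | 7-hydroxy-7-methyl-3-[(1R,6R)-6-methyl-2-oxocyclohex-3-en-1-yl]-6H-isochromene-6,8(7H)-dione (both C-7 epimers) | CC1(O)C(=O)C=C2C=C([C@@H]3C(=O)C=CC[C@H]3C)OC=C2C1=O
F6 | step 8 | (2R,3R,4S)-3-[(tert-butyldimethylsilyl)oxy]-2,4-dimethylhexanal | CC[C@H](C)[C@@H](O[Si](C)(C)C(C)(C)C)[C@@H](C)C=O
F7 | step 8 | (2R,3R,4S)-3-[(tert-butyldimethylsilyl)oxy]-2,4-dimethylhexanoic acid | CC[C@H](C)[C@@H](O[Si](C)(C)C(C)(C)C)[C@@H](C)C(=O)O
F8 | step 8 | O-silyl muyocopronone A, (7S) ester | CC[C@H](C)[C@@H](O[Si](C)(C)C(C)(C)C)[C@@H](C)C(=O)O[C@@]1(C)C(=O)C=C2C=C([C@@H]3C(=O)C=CC[C@H]3C)OC=C2C1=O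
F9 | step 8 | 7-epi-O-silyl muyocopronone A, (7R) ester | CC[C@H](C)[C@@H](O[Si](C)(C)C(C)(C)C)[C@@H](C)C(=O)O[C@]1(C)C(=O)C=C2C=C([C@@H]3C(=O)C=CC[C@H]3C)OC=C2C1=O
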